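## Analysis of the target

Plakortone L is a cis-fused 2,6-dioxabicyclo[3.3.0]octan-3-one. Ring A, the γ-lactone (C1 carbonyl, C2 methylene, C3, C4 and the lactone oxygen), shares the C3–C4 bond with ring B, an oxolane (C3, C4, C5, C6 and the ether oxygen). C3 is the fusion CH on the ether oxygen, C4 the fusion carbon bearing a methyl group and the lactone oxygen, C5 the ring methylene, and C6 the ether carbon carrying a methyl group and the chain C7–C18 that ends in phenyl. All three stereocentres are S: the C3 hydrogen and the C4 methyl share the convex face, the chain on C6 lies on that same face, and the C6 methyl points to the lactone side. C4 and C6 are fully substituted carbinol carbons, 1,3-related across C5, so neither can be epimerised or corrected once made, and at C6 the two carbon substituents (CH3 and CH2R) differ little in size. The sensitive element is the β-alkoxy lactone: base can open the oxolane by elimination of the C3 oxygen from the C2 enolate, and strong acid can ionise the tertiary C–O bonds. The lactone itself is easy, since it forms from a C1 alcohol and the cis C4 oxygen. What is hard is building the quaternary C6 in the right sense relative to C3 and C4 while attaching a long unfunctionalised chain. The strategy rests on the substitution pattern of C6: it holds an oxygen, a methyl group and a methylene (C7) that begins the chain, which is the pattern left when an oxygen and a carbon group add across a 2-methylallyl alkene (C6=C7), and the oxygen concerned, on C3, sits γ to that alkene.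

## Retrosynthetic reasoning

**Lactone acyl–oxygen bond.** Target 22 is opened at the O–C1 bond and C1 is lowered to the alcohol level, giving diol 19. The β-alkoxy lactone is the only base-sensitive function and should appear last. Forward, oxidation of the primary alcohol of 19 must pass through aldehyde 20 and lactol 21 to 22. The C3 arm and the C4 hydroxyl are cis on the oxolane, so only the cis-fused lactone can form.

**Protecting groups and chain saturation.** The free C4 hydroxyl and the saturated chain of 18 are traced to a C4 benzyl ether and a C8=C9 double bond in 17, because a single hydrogenation removes both. The primary oxygen stays silylated until 18 and is released by fluoride to give 19, so only one hydroxyl is free when the chain is attached.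

**O–C6 and C7–C8 (the key disconnection).** Compound 17 is cut at both bonds at once, which returns hydroxy alkene 8 and bromoalkene 16. Cutting here, rather than at C6–C7 or at a ring C–C bond, removes the quaternary C6 stereocentre, the oxolane and the whole side chain in one step. It leaves one fragment with all the oxygen functions and the two other stereocentres, and one plain hydrocarbon halide. The forward reaction has to add the C3 oxygen and the alkenyl carbon syn across C6=C7, with oxygen at the substituted carbon and C7 trans to the C3 arm. Two features of 8 were fixed with this step in mind: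
- The C4 oxygen is carried as a benzyl ether and not as a free hydroxyl. A tertiary homoallylic alkoxide bound to palladium can undergo β-carbon elimination (retro-allylation), which would break C4–C5 and pass the 2-methylallyl group to the alkenyl partner. The ether closes that path at no extra cost, since it also serves as the chelating group earlier and leaves in the hydrogenation.
- The primary oxygen carries a triisopropylsilyl group, because a smaller silyl group 1,3 to the C3 alkoxide could migrate under the basic conditions.

**Bromoalkene 16.** The C–Br bond is traced to hydrozirconation–bromination of alkyne 14, which fixes the (E) geometry. The geometry is not needed in the product, but the (E)-bromide resists base-induced elimination. Alkyne 14 comes by one-carbon homologation of aldehyde 13, 13 by oxidative cleavage of alkene 11, and 11 by joining the aryl–alkyl bond from bromide 9 and Grignard reagent 10. All of this is functional-group chemistry on an unbranched chain.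

**C2–C3 bond.** Silyl ether 8 comes from diol 7 and this from ester 6. The C2–C3 bond of 6 is cut to aldehyde 5 and a silyl ketene acetal of an acetate ester. The cut is made here because the benzyloxy group on C4 can chelate with the aldehyde oxygen, so the existing C4 centre directs the new C3 centre. Attack from the methyl face of the chelate gives the required (3S,4S) pair.

**C4–C5 bond.** Aldehyde 5 comes from ester 4 and its parent alcohol 3. Compound 3 is cut at C4–C5 into pyruvate 1 and isobutene 2. A catalytic enantioselective carbonyl-ene reaction forms this bond, sets the quaternary C4, and delivers the C6=C7 methylene in the place where the key step needs it.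

## Alternatives that were turned down

**Alternative 1: ketal-triggered Prins closure ending in lactonisation.**
- Disconnection: O–C6, C5–C6 and the lactone O–C4 bond are cut together. This returns tert-butyl (3S)-3-hydroxy-4-methylpent-4-enoate A1 and the dimethyl ketal (13,13-dimethoxytetradec-11-yn-1-yl)benzene A2.
- Forward key step: a silyl triflate would exchange the C3 hydroxyl of A1 into ketal A2. The isopropenyl terminus C5 attacks the oxocarbenium ion at C6, and the ester carbonyl captures the tertiary C4 cation with loss of the tert-butyl group. This gives alkynyl lactone A3, and alkyne hydrogenation would finish.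
- For: both rings, three bonds and two stereocentres form in one operation from two small pieces, and the tether forces C4 into the cis-fused arrangement. In step count it is clearly shorter than the chosen route.
- Against: the C5–C6 bond forms by a 5-endo attack of an alkene attached directly to the oxygen-bearing carbon, a geometry with poor overlap. The same Lewis acid can ionise the allylic C3–O bond and erase C3. C6 depends on telling a methyl from a slim alkynyl group on the oxocarbenium carbon, and the substrate offers no handle for that.
- Comparison: the chosen route is about twice as long, but its ring closes in the 5-exo mode of an established catalytic reaction, and C6 is set in an organised cyclic transition state tied to C3.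

**Alternative 2: dichloroketene [2+2] on a dihydrofuran, then Baeyer–Villiger oxidation.**
- Disconnection: the lactone is traced to a cyclobutanone by oxygen insertion into C1–C4, and this to a cycloaddition forming C2–C3 and C1–C4 on dihydrofuran A4, tert-butyl{[(2R)-2,4-dimethyl-2,3-dihydrofuran-2-yl]methoxy}diphenylsilane.
- Forward key step: dichloroketene A5 adds across the enol ether C3=C4 of A4 on the face away from the silyloxymethyl group, giving the cis-fused dichlorocyclobutanone A6. Dechlorination, Baeyer–Villiger oxidation with migration of the quaternary C4, then desilylation, oxidation, olefination and hydrogenation to grow the chain would follow.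
- For: the regiochemistry of the cycloaddition (enol ether polarisation) and of the oxygen insertion (the more substituted carbon migrates with retention) is highly dependable, and the cis fusion is automatic. On the lactone annulation itself this route is stronger than the chosen one.
- Against: C6 must already exist as a quaternary stereocentre in A4, which needs its own asymmetric synthesis. The facial choice rests on CH2OSi against CH3 at a carbon two atoms from either alkene terminus. The chain is attached only afterwards, in four more steps, one of which exposes the β-alkoxy lactone to a basic ylide.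
- Comparison: the chosen key step creates C6 and attaches the complete chain in the same operation, which is where this alternative is weakest.

**Alternative 3: carbenoid C–H insertion into a secondary ether.**
- Disconnection: C5–C6, with C4 as a ketone, back to α-alkoxy diazoketone A7, methyl (3S)-5-diazo-4-oxo-3-{[(2S)-14-phenyltetradecan-2-yl]oxy}pentanoate.
- Forward key step: a dirhodium tetracarboxylate catalyst would generate a carbenoid whose carbon C5 inserts into the tertiary C6–H bond next to the ether oxygen. This gives oxolanone A8, methyl 2-[(2S,5S)-5-methyl-3-oxo-5-(12-phenyldodecyl)oxolan-2-yl]acetate. Methyl addition to the C4 ketone anti to the C3 arm and lactonisation would follow.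
- For: insertion proceeds with retention, so C6 is copied from a simple secondary carbinol centre. On the security of the C6 configuration this is stronger than the chosen route, which relies on diastereoselection.
- Against: A7 needs a stereospecific ether link between two secondary stereocentres and a diazoketone beside an ester. In A8 the C3 hydrogen is α to the ketone and the ring oxygen is β to the ester, so epimerisation and β-elimination threaten. The methyl addition must be face-selective and must outrun enolisation. The route is longer.
- Comparison: the chosen route installs C4 first as a fixed quaternary carbinol and never passes through an epimerisable ketone. The price is a C6 selectivity that has to be earned in the key step.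

Key step: step 11

Assumption: phenylmagnesium bromide 10 is bought as a THF solution (it is the Grignard reagent of bromobenzene), and the (S,S) ligand antipode is taken to give the (S)-alcohol in step 1 by analogy with glyoxylate ene reactions of the same catalyst.

## Route

Step 1
Reactants: 1 methyl pyruvate; 2 isobutene (2-methylpropene)
Product: 3 methyl (2S)-2-hydroxy-2,4-dimethylpent-4-enoate
Conditions: [Cu((S,S)-tBu-box)](SbF6)2 (10 mol%), isobutene (excess, condensed), CH2Cl2, 0 → 40 °C, sealed vessel
Reagents that add atoms: none
Why: Enantioselective carbonyl-ene reaction: the pyruvate chelates the divalent copper bis(oxazoline) Lewis acid through both carbonyl oxygens, the ligand leaves the Si face of the ketone open, and the ene shift of isobutene forms C4–C5 and the C6=C7 methylene, Si-face attack corresponding to (S) at C4; the ligand antipode would be used if the sense proved opposite.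

Step 2
Reactants: 3 methyl (2S)-2-hydroxy-2,4-dimethylpent-4-enoate
Product: 4 methyl (2S)-2-(benzyloxy)-2,4-dimethylpent-4-enoate
Conditions: NaH (1.2 equiv), BnBr (1.3 equiv), Bu4NI (5 mol%), THF–DMF, 0 °C → rt
Reagents that add atoms: benzyl bromide, BrCc1ccccc1
Why: Williamson etherification of the tertiary alkoxide; C4 has no hydrogen and the ester has no α-hydrogen, so base can neither racemise nor enolise, and acid (which would lactonise the ester onto the 2-methylallyl group) is avoided.

Step 3
Reactants: 4 methyl (2S)-2-(benzyloxy)-2,4-dimethylpent-4-enoate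
Product: 5 (2S)-2-(benzyloxy)-2,4-dimethylpent-4-enal
Conditions: iBu2AlH (1.1 equiv), CH2Cl2, −78 °C; MeOH, then aq. potassium sodium tartrate
Reagents that add atoms: none
Why: Partial reduction of an α-alkoxy ester: the aluminium hemiacetal is held by chelation to the benzyloxy oxygen and shielded by the quaternary α-carbon, so it should persist at −78 °C until work-up; the aldehyde has no α-hydrogen, is configurationally stable and is used crude.

Step 4
Reactants: 5 (2S)-2-(benzyloxy)-2,4-dimethylpent-4-enal
Product: 6 methyl (3S,4S)-4-(benzyloxy)-3-hydroxy-4,6-dimethylhept-6-enoate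
Conditions: MgBr2·OEt2 (3 equiv), CH2Cl2, −78 °C, 15 min; 1-(tert-butyldimethylsilyloxy)-1-methoxyethene (2 equiv), −78 → −30 °C; aq. NH4Cl, then 1 M HCl
Reagents that add atoms: 1-(tert-butyldimethylsilyloxy)-1-methoxyethene, C=C(OC)O[Si](C)(C)C(C)(C)C
Why: Chelation-controlled Mukaiyama aldol addition: magnesium bridges the aldehyde and benzyloxy oxygens in a five-membered Cram chelate and the ketene acetal attacks C3 from the face of the C4 methyl group, opposite the larger 2-methylallyl group, which corresponds to (3S); MgBr2 is a mild Lewis acid chosen to spare the 1,1-disubstituted alkene.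

Step 5
Reactants: 6 methyl (3S,4S)-4-(benzyloxy)-3-hydroxy-4,6-dimethylhept-6-enoate
Product: 7 (3S,4S)-4-(benzyloxy)-4,6-dimethylhept-6-ene-1,3-diol
Conditions: LiAlH4 (1.5 equiv), THF, 0 °C; H2O, 15% aq. NaOH, H2O
Reagents that add atoms: none
Why: Hydride reduction of the methyl ester to the primary alcohol; the benzyl ether and the isolated alkene are inert to LiAlH4 and no stereocentre is touched.

Step 6
Reactants: 7 (3S,4S)-4-(benzyloxy)-4,6-dimethylhept-6-ene-1,3-diol
Product: 8 (3S,4S)-4-(benzyloxy)-4,6-dimethyl-1-[(triisopropylsilyl)oxy]hept-6-en-3-ol
Conditions: iPr3SiCl (1.1 equiv), imidazole (2.2 equiv), CH2Cl2, 0 °C → rt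
Reagents that add atoms: chlorotriisopropylsilane, CC(C)[Si](Cl)(C(C)C)C(C)C
Why: Selective silylation of the primary hydroxyl, the C3 hydroxyl being secondary and flanked by the quaternary C4; the bulky triisopropylsilyl group is chosen because it should not migrate to the C3 alkoxide under the basic conditions of step 11.

Step 7
Reactants: 9 11-bromoundec-1-ene; 10 phenylmagnesium bromide
Product: 11 11-phenylundec-1-ene
Conditions: Li2CuCl4 (3 mol%), THF, 0 °C → rt
Reagents that add atoms: none
Why: Copper-catalysed Kochi-type coupling of an aryl Grignard reagent with a primary alkyl bromide; the terminal alkene does not take part.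

Step 8
Reactants: 11 11-phenylundec-1-ene
Product: 13 10-phenyldecanal, via secondary ozonide 12 (not isolated)
Conditions: O3, CH2Cl2, −78 °C (to first blue colour); PPh3 (1.2 equiv), −78 °C → rt
Reagents that add atoms: ozone, [O-][O+]=O
Why: Ozonolysis with reductive work-up; the monosubstituted alkene reacts far faster than the benzene ring at −78 °C and phosphine reduction of the 1,2,4-trioxolane stops at the aldehyde.

Step 9
Reactants: 13 10-phenyldecanal
Product: 14 11-phenylundec-1-yne
Conditions: dimethyl (1-diazo-2-oxopropyl)phosphonate (1.3 equiv), K2CO3 (2 equiv), MeOH, 0 °C → rt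
Reagents that add atoms: dimethyl (1-diazo-2-oxopropyl)phosphonate, CC(=O)C(=[N+]=[N-])P(=O)(OC)OC
Why: Ohira–Bestmann variant of the Seyferth–Gilbert homologation: methanolysis releases the diazomethylphosphonate anion, which converts the aldehyde into the terminal alkyne with one added carbon under carbonate conditions mild enough for an enolisable aldehyde.

Step 10
Reactants: 14 11-phenylundec-1-yne
Product: 16 (E)-1-bromo-11-phenylundec-1-ene, via alkenylzirconocene chloride 15 (not isolated)
Conditions: Cp2Zr(H)Cl (1.3 equiv), THF, rt; NBS (1.3 equiv), 0 °C
Reagents that add atoms: N-bromosuccinimide, O=C1CCC(=O)N1Br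
Why: Hydrozirconation adds Zr–H syn across the terminal alkyne with zirconium on the terminal carbon, and bromination cleaves the C–Zr bond with retention, so only the (E)-bromide should form; in this isomer the vinylic hydrogen is cis to bromine, which makes it resistant to base-induced anti elimination in step 11.

Step 11
Reactants: 8 (3S,4S)-4-(benzyloxy)-4,6-dimethyl-1-[(triisopropylsilyl)oxy]hept-6-en-3-ol; 16 (E)-1-bromo-11-phenylundec-1-ene (1.5 equiv)
Product: 17 {2-[(2S,3S,5S)-3-(benzyloxy)-3,5-dimethyl-5-[(2E)-12-phenyldodec-2-en-1-yl]oxolan-2-yl]ethoxy}tri(propan-2-yl)silane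
Conditions: Pd2(dba)3 (2 mol%), bis[2-(diphenylphosphino)phenyl] ether (DPE-Phos, 4 mol%), NaOtBu (2 equiv), THF, 65 °C
Reagents that add atoms: none
Why: Oxidative addition of 16 to the zerovalent palladium–bisphosphine complex and exchange of bromide for the sodium alkoxide of 8 should give an alkenylpalladium alkoxide; the C6=C7 alkene then inserts syn into the Pd–O bond (O–C6 formed, palladium on C7) and C–C reductive elimination joins C7 to C8 with retention of the (E) geometry. The closest known reaction type is the palladium-catalysed carboetherification of γ-hydroxy alkenes with aryl or alkenyl bromides, which is established for hindered alcohols and for 1,1-disubstituted alkenes. The oxolane closes in the 5-exo-trig mode, helped by the fully substituted C4 (Thorpe–Ingold effect). The new stereocentre C6 is controlled by C3: in the organised insertion transition state palladium bridges the C3 oxygen and C7 on one face of the forming ring, and the silyloxyethyl arm on C3 should take the pseudo-equatorial position on the other face, away from the ligated metal, so that C7 ends trans to the arm and the C6 methyl cis to it, which is (5S). C4 carries a substituent on each face (methyl syn to C7, benzyloxy syn to the C6 methyl) and should bias the choice little. The step also needs insertion to win over β-hydride elimination of the secondary alkoxide and over C–O reductive elimination; once insertion has occurred the alkylpalladium has no β-hydrogen, because C6 is fully substituted, so reductive elimination is its only forward path. The benzyl ether on the C4 oxygen removes the retro-allylation channel of a tertiary homoallylic alkoxide, the triisopropylsilyl ether resists alkoxide-induced migration, and the (E)-bromide resists dehydrobromination by NaOtBu.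

Step 12
Reactants: 17 {2-[(2S,3S,5S)-3-(benzyloxy)-3,5-dimethyl-5-[(2E)-12-phenyldodec-2-en-1-yl]oxolan-2-yl]ethoxy}tri(propan-2-yl)silane
Product: 18 (2S,3S,5S)-3,5-dimethyl-5-(12-phenyldodecyl)-2-{2-[(triisopropylsilyl)oxy]ethyl}oxolan-3-ol
Conditions: H2 (1 atm), 10% Pd/C, EtOAc–EtOH, rt
Reagents that add atoms: none
Why: Heterogeneous hydrogenation saturates the disubstituted C8=C9 alkene and the same catalyst hydrogenolyses the benzylic C–O bond of the tertiary benzyl ether; the silyl ether, the oxolane and the terminal phenyl ring are stable under neutral conditions at 1 atm.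

Step 13
Reactants: 18 (2S,3S,5S)-3,5-dimethyl-5-(12-phenyldodecyl)-2-{2-[(triisopropylsilyl)oxy]ethyl}oxolan-3-ol
Product: 19 (2S,3S,5S)-2-(2-hydroxyethyl)-3,5-dimethyl-5-(12-phenyldodecyl)oxolan-3-ol
Conditions: Bu4NF (1.5 equiv), THF, 0 °C → rt
Reagents that add atoms: none
Why: Fluoride cleavage of the primary silyl ether, driven by the Si–F bond; the tertiary alcohol and the ether ring are inert.

Step 14
Reactants: 19 (2S,3S,5S)-2-(2-hydroxyethyl)-3,5-dimethyl-5-(12-phenyldodecyl)oxolan-3-ol
Product: 22 plakortone L [(3aS,5S,6aS)-5,6a-dimethyl-5-(12-phenyldodecyl)tetrahydrofuro[3,2-b]furan-2(3H)-one], via hydroxy aldehyde 20 (not isolated), via lactol 21 (not isolated)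
Conditions: TEMPO (0.2 equiv), PhI(OAc)2 (2.5 equiv), CH2Cl2, rt
Reagents that add atoms: none
Why: Oxoammonium-mediated oxidative lactonisation of a 1,4-diol: only the primary alcohol is oxidised, the aldehyde is trapped by the cis tertiary C4 hydroxyl as the lactol, and a second oxidation gives the γ-lactone; the medium is weakly acidic, so the β-alkoxy carbonyl compounds are not exposed to base.

## Compound list

1 | methyl pyruvate | CC(=O)C(=O)OC | starting material
2 | isobutene (2-methylpropene) | CC(C)=C | starting material
3 | methyl (2S)-2-hydroxy-2,4-dimethylpent-4-enoate | CC(=C)C[C@](C)(O)C(=O)OC | intermediate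
4 | methyl (2S)-2-(benzyloxy)-2,4-dimethylpent-4-enoate | CC(=C)C[C@](C)(OCc1ccccc1)C(=O)OC | intermediate
5 | (2S)-2-(benzyloxy)-2,4-dimethylpent-4-enal | CC(=C)C[C@](C)(OCc1ccccc1)C=O | intermediate
6 | methyl (3S,4S)-4-(benzyloxy)-3-hydroxy-4,6-dimethylhept-6-enoate | CC(=C)C[C@](C)(OCc1ccccc1)[C@@H](O)CC(=O)OC | intermediate
7 | (3S,4S)-4-(benzyloxy)-4,6-dimethylhept-6-ene-1,3-diol | CC(=C)C[C@](C)(OCc1ccccc1)[C@@H](O)CCO | intermediate
8 | (3S,4S)-4-(benzyloxy)-4,6-dimethyl-1-[(triisopropylsilyl)oxy]hept-6-en-3-ol | CC(=C)C[C@](C)(OCc1ccccc1)[C@@H](O)CCO[Si](C(C)C)(C(C)C)C(C)C | intermediate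
9 | 11-bromoundec-1-ene | C=CCCCCCCCCCBr | starting material
10 | phenylmagnesium bromide | Br[Mg]c1ccccc1 | starting material
11 | 11-phenylundec-1-ene | C=CCCCCCCCCCc1ccccc1 | intermediate
12 | 3-(9-phenylnonyl)-1,2,4-trioxolane (racemic) | C1OC(CCCCCCCCCc2ccccc2)OO1 | intermediate
13 | 10-phenyldecanal | O=CCCCCCCCCCc1ccccc1 | intermediate
14 | 11-phenylundec-1-yne | C#CCCCCCCCCCc1ccccc1 | intermediate
15 | chlorobis(cyclopentadienyl)[(E)-11-phenylundec-1-en-1-yl]zirconium | Cl[Zr](/C=C/CCCCCCCCCc1ccccc1)(C1C=CC=C1)C1C=CC=C1 | intermediate
16 | (E)-1-bromo-11-phenylundec-1-ene | Br/C=C/CCCCCCCCCc1ccccc1 | intermediate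
17 | {2-[(2S,3S,5S)-3-(benzyloxy)-3,5-dimethyl-5-[(2E)-12-phenyldodec-2-en-1-yl]oxolan-2-yl]ethoxy}tri(propan-2-yl)silane | C[C@]1(C/C=C/CCCCCCCCCc2ccccc2)C[C@](C)(OCc2ccccc2)[C@H](CCO[Si](C(C)C)(C(C)C)C(C)C)O1 | intermediate
18 | (2S,3S,5S)-3,5-dimethyl-5-(12-phenyldodecyl)-2-{2-[(triisopropylsilyl)oxy]ethyl}oxolan-3-ol | C[C@]1(CCCCCCCCCCCCc2ccccc2)C[C@](C)(O)[C@H](CCO[Si](C(C)C)(C(C)C)C(C)C)O1 | intermediate
19 | (2S,3S,5S)-2-(2-hydroxyethyl)-3,5-dimethyl-5-(12-phenyldodecyl)oxolan-3-ol | C[C@]1(CCCCCCCCCCCCc2ccccc2)C[C@](C)(O)[C@H](CCO)O1 | intermediate
20 | 2-[(2S,3S,5S)-3-hydroxy-3,5-dimethyl-5-(12-phenyldodecyl)oxolan-2-yl]acetaldehyde | C[C@]1(CCCCCCCCCCCCc2ccccc2)C[C@](C)(O)[C@H](CC=O)O1 | intermediate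
21 | (3aS,5S,6aS)-5,6a-dimethyl-5-(12-phenyldodecyl)hexahydrofuro[3,2-b]furan-2-ol (both configurations at C2) | C[C@]1(CCCCCCCCCCCCc2ccccc2)C[C@]2(C)OC(O)C[C@@H]2O1 | intermediate
22 | plakortone L, (3aS,5S,6aS)-5,6a-dimethyl-5-(12-phenyldodecyl)tetrahydrofuro[3,2-b]furan-2(3H)-one | C[C@]1(CCCCCCCCCCCCc2ccccc2)C[C@]2(C)OC(=O)C[C@@H]2O1 | target

## Step count and least certain steps

Total: 14 steps. Longest linear sequence: 10 steps (steps 1–6 and 11–14); the chain fragment takes 4 steps (7–10).

**Step 11 (key step).** The main danger is poor facial selectivity in the syn-oxypalladation: C3 alone has to distinguish two faces of an alkene whose substituents are CH3 and CH2, and the quaternary C4 does not help. Beside this, β-hydride elimination from the hindered secondary palladium alkoxide (oxidation at C3 with reduction of the bromide) and C–O reductive elimination can drain the catalyst. Fallback, from 8 and 11, returning at 18: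
- A Mukaiyama aerobic oxidative cyclisation of 8 should close the same oxolane with the hydroxymethyl group trans to the C3 arm. Conditions: Co(modp)2, the divalent cobalt bis-chelate of 1-morpholinocarbamoyl-4,4-dimethylpentane-1,3-dione, with O2, tBuOOH, iPrOH, 55 °C. The product is [(2R,4S,5S)-4-(benzyloxy)-2,4-dimethyl-5-{2-[(triisopropylsilyl)oxy]ethyl}oxolan-2-yl]methanol F1.
- Dess–Martin oxidation gives (2R,4S,5S)-4-(benzyloxy)-2,4-dimethyl-5-{2-[(triisopropylsilyl)oxy]ethyl}oxolane-2-carbaldehyde F2.
- In parallel, radical anti-Markovnikov addition of HBr to alkene 11 (dibenzoyl peroxide, hexane) gives (11-bromoundecyl)benzene F3, and PPh3 converts this into triphenyl(11-phenylundecyl)phosphonium bromide F4.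
- Wittig olefination of F2 with the ylide of F4 (NaN(SiMe3)2, THF, −78 → 0 °C) gives {2-[(2S,3S,5R)-3-(benzyloxy)-3,5-dimethyl-5-[(1Z)-12-phenyldodec-1-en-1-yl]oxolan-2-yl]ethoxy}tri(propan-2-yl)silane F5.
- Hydrogenation under the conditions of step 12 saturates C7=C8 and removes the benzyl group, which gives 18.

**Step 4.** The methyl and 2-methylallyl faces of the chelate may be discriminated too weakly, and the Lewis-acid-activated aldehyde may close onto the 2-methylallyl alkene in a Prins or ene reaction. Fallback, from 5, returning at 7: reagent control replaces chelation control. The doubly deprotonated acetate (S)-2-hydroxy-1,2,2-triphenylethyl acetate ((S)-HYTRA; LDA, THF, then MgBr2, about −110 °C) is added to 5 to give (1S)-2-hydroxy-1,2,2-triphenylethyl (3S,4S)-4-(benzyloxy)-3-hydroxy-4,6-dimethylhept-6-enoate F6. LiAlH4 reduction releases the auxiliary diol and gives 7 directly.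

**Step 2.** O-alkylation of the hindered tertiary alkoxide may be slow enough for intermolecular transesterification of the α-alkoxido ester to compete. Fallback, from 3, returning at 5 (steps 2 and 3 are bypassed):
- LiAlH4 reduces 3 to (2S)-2,4-dimethylpent-4-ene-1,2-diol F7.
- Benzaldehyde dimethyl acetal with pyridinium p-toluenesulfonate gives (4S)-4-methyl-4-(2-methylprop-2-en-1-yl)-2-phenyl-1,3-dioxolane F8.
- iBu2AlH (CH2Cl2, 0 °C) opens the acetal at the less hindered oxygen, leaving the benzyl group on the tertiary oxygen: (2S)-2-(benzyloxy)-2,4-dimethylpent-4-en-1-ol F9.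
- Swern oxidation of F9 gives 5.

**Step 12.** Hydrogenolysis of the hindered tertiary benzyl ether may stall after the alkene has been reduced, and an acidic catalyst batch may strip the silyl ether early. Fallback, from 17, returning at 18: the two events are separated. Hydrogenation over Pd/C poisoned with pyridine (EtOAc) reduces only the alkene, giving {2-[(2S,3S,5S)-3-(benzyloxy)-3,5-dimethyl-5-(12-phenyldodecyl)oxolan-2-yl]ethoxy}tri(propan-2-yl)silane F10. The benzyl ether is then cleaved by electron transfer from lithium 4,4'-di-tert-butylbiphenylide (THF, −78 °C), which leaves the monoalkylbenzene terminus and the silyl ether alone and gives 18.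

## Further compounds

F1 | step 11 | [(2R,4S,5S)-4-(benzyloxy)-2,4-dimethyl-5-{2-[(triisopropylsilyl)oxy]ethyl}oxolan-2-yl]methanol | C[C@]1(CO)C[C@](C)(OCc2ccccc2)[C@H](CCO[Si](C(C)C)(C(C)C)C(C)C)O1
F2 | step 11 | (2R,4S,5S)-4-(benzyloxy)-2,4-dimethyl-5-{2-[(triisopropylsilyl)oxy]ethyl}oxolane-2-carbaldehyde | C[C@]1(C=O)C[C@](C)(OCc2ccccc2)[C@H](CCO[Si](C(C)C)(C(C)C)C(C)C)O1
F3 | step 11 | (11-bromoundecyl)benzene | BrCCCCCCCCCCCc1ccccc1
F4 | step 11 | triphenyl(11-phenylundecyl)phosphonium bromide | [Br-].c1ccccc1CCCCCCCCCCC[P+](c1ccccc1)(c1ccccc1)c1ccccc1
F5 | step 11 | {2-[(2S,3S,5R)-3-(benzyloxy)-3,5-dimethyl-5-[(1Z)-12-phenyldodec-1-en-1-yl]oxolan-2-yl]ethoxy}tri(propan-2-yl)silane | C[C@]1(/C=C\CCCCCCCCCCc2ccccc2)C[C@](C)(OCc2ccccc2)[C@H](CCO[Si](C(C)C)(C(C)C)C(C)C)O1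
F6 | step 4 | (1S)-2-hydroxy-1,2,2-triphenylethyl (3S,4S)-4-(benzyloxy)-3-hydroxy-4,6-dimethylhept-6-enoate | CC(=C)C[C@](C)(OCc1ccccc1)[C@@H](O)CC(=O)O[C@@H](c1ccccc1)C(O)(c1ccccc1)c1ccccc1
F7 | step 2 | (2S)-2,4-dimethylpent-4-ene-1,2-diol | CC(=C)C[C@](C)(O)CO
F8 | step 2 | (4S)-4-methyl-4-(2-methylprop-2-en-1-yl)-2-phenyl-1,3-dioxolane (either configuration at C2) | CC(=C)C[C@@]1(C)COC(c2ccccc2)O1
F9 | step 2 | (2S)-2-(benzyloxy)-2,4-dimethylpent-4-en-1-ol | CC(=C)C[C@](C)(OCc1ccccc1)CO
F10 | step 12 | {2-[(2S,3S,5S)-3-(benzyloxy)-3,5-dimethyl-5-(12-phenyldodecyl)oxolan-2-yl]ethoxy}tri(propan-2-yl)silane | C[C@]1(CCCCCCCCCCCCc2ccccc2)C[C@](C)(OCc2ccccc2)[C@H](CCO[Si](C(C)C)(C(C)C)C(C)C)O1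
A1 | alternative 1 | tert-butyl (3S)-3-hydroxy-4-methylpent-4-enoate | CC(=C)[C@@H](O)CC(=O)OC(C)(C)C
A2 | alternative 1 | (13,13-dimethoxytetradec-11-yn-1-yl)benzene | CC(OC)(OC)C#CCCCCCCCCCCc1ccccc1
A3 | alternative 1 | (3aS,5R,6aS)-5,6a-dimethyl-5-(12-phenyldodec-1-yn-1-yl)tetrahydrofuro[3,2-b]furan-2(3H)-one | C[C@]1(C#CCCCCCCCCCCc2ccccc2)C[C@]2(C)OC(=O)C[C@@H]2O1
A4 | alternative 2 | tert-butyl{[(2R)-2,4-dimethyl-2,3-dihydrofuran-2-yl]methoxy}diphenylsilane | C[C@]1(CO[Si](c2ccccc2)(c2ccccc2)C(C)(C)C)CC(C)=CO1
A5 | alternative 2 | dichloroketene | ClC(Cl)=C=O
A6 | alternative 2 | (1R,3R,5S)-3-{[(tert-butyldiphenylsilyl)oxy]methyl}-7,7-dichloro-3,5-dimethyl-2-oxabicyclo[3.2.0]heptan-6-one | C[C@]1(CO[Si](c3ccccc3)(c3ccccc3)C(C)(C)C)C[C@]2(C)C(=O)C(Cl)(Cl)[C@@H]2O1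
A7 | alternative 3 | methyl (3S)-5-diazo-4-oxo-3-{[(2S)-14-phenyltetradecan-2-yl]oxy}pentanoate | C[C@@H](CCCCCCCCCCCCc1ccccc1)O[C@@H](CC(=O)OC)C(=O)C=[N+]=[N-]
A8 | alternative 3 | methyl 2-[(2S,5S)-5-methyl-3-oxo-5-(12-phenyldodecyl)oxolan-2-yl]acetate | C[C@]1(CCCCCCCCCCCCc2ccccc2)CC(=O)[C@H](CC(=O)OC)O1
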